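Against links, isomer of the product stands lower late in the winter run at 35 °C than late in the dawn run at 20 °C: 0.355 against 0.563. I call this number the isomer ratio, isomer of the product over links as fractions of the charge, summed over the flat late readings of a run; it is an apparent equilibrium constant.

| setting | dawn | winter | epsilon | beta |
|---|---|---|---|---|
| first end groups | 0.10 M (fed, over 20 s) | 0.10 M (fed, over 20 s) | 0.10 M (fed, over 20 s) | 0.10 M |
| second end groups | 0.14 M | 0.22 M | 0.100 M | 0.100 M |
| third end groups | 0.025 M | 0.025 M | 0.0250 M | 0.0250 M |
| temperature | 20 °C | 35 °C | 35 °C | 35 °C |
| remark | run made earlier | run made earlier |  | everything together at the start |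
| time |  |  | 4.0 min | 2.0 min |

- dawn (time / min: links / %, isomer of the product / %): 2.00: 51.0, 20.7; 3.00: 48.4, 24.7; 5.00: 45.0, 25.1; 6.00: 44.3, 25.2
- winter (time / min: links / %, isomer of the product / %): 0.417: 58.8, 13.5; 1.00: 55.6, 19.8; 2.00: 57.2, 18.7; 3.00: 55.7, 21.3

(readings scatter by 1 percentage point)

- the flask that ends with the higher share of links in all that became links or isomer of the product, or "neither" when 2 percentage points or less lies between them (epsilon / beta / neither)
- share of links in all that became links or isomer of the product, epsilon
- share of links in all that became links or isomer of the product, beta

- a species is counted by the first end groups in it: one homo dimer counts as two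
- the numbers in the tables scatter by 1 percentage point (one standard deviation)
- steps under discussion: first end groups + second end groups <-> links; second end groups + third end groups -> links of the second sort; links <-> isomer of the product; 2 first end groups -> homo dimer

Links and isomer of the product turn into each other one for one, so the ratio holds no concentration. Past relaxation, links over links plus isomer is then read straight off it, and the winter ratio gives 73.8 %. Epsilon and beta both stand at 35 °C, so I commit to that share for both, with no difference beyond the margin of 2 percentage points.

One number is enough if two things hold. The first is that both flasks are past relaxation. The winter ratio reads 0.230 at 0.417 min, 0.356 at 1.00 min and 0.382 at 3.00 min, so within the scatter it is flat from 1.00 min, earlier than beta's 2.0 min and epsilon's 4.0 min. The second is that the winter ratio carries over to another amount of second end groups, and this I cannot test: they stood at 0.14 M in dawn and 0.22 M in winter, against 0.100 M in the new flasks, and temperature changed between the two runs as well.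

The forecast says neither, with 73 % (70 % to 76 %) for epsilon and 73.5 % (70 % to 77 %) for beta, holding that “the plateau share depends on temperature, not on concentrations”.

The flasks give 73.4 % for epsilon and 73.4 % for beta, so the answer is neither.

    first end groups + second end groups ⇌ links (K = 21.0 M⁻¹, k = 1.33 M⁻¹ s⁻¹, Ea = 49.0 kJ mol⁻¹, ΔH = −35.0 kJ mol⁻¹)
    second end groups + third end groups → links of the second sort (k = 1.68 M⁻¹ s⁻¹, Ea = 55.0 kJ mol⁻¹)
    links ⇌ isomer of the product (K = 0.360, k = 0.0312 s⁻¹, Ea = 86.0 kJ mol⁻¹, ΔH = −24.0 kJ mol⁻¹)
    2 first end groups → homo dimer (k = 0.0144 M⁻¹ s⁻¹, Ea = 60.0 kJ mol⁻¹)
    (constants at 35 °C)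

Epsilon ends with links at 30.5 % and isomer of the product at 11.0 %, a ratio of 0.361, and the relaxation half-life of that step, both ways together, is 0.0980 min, short against 4.0 min. For the neighbour, epsilon run at 20 °C, I put the dawn ratio 0.563 in place of the winter 0.355, which means a share of 64.0 %. But the dawn ratio reads 0.510 at 3.00 min and first reads flat at 5.00 min, later than the neighbour's 4.0 min, so I expect its share slightly higher. The neighbour ends with isomer of the product at 19.4 % of the charge and a share of links of 64.7 %.

(The numbers in the tables were generated by integration for substances that don't exist; the scatter is artificial.)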